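Ring A of the coumarin (C4a, C5, C6, C7, C8, C8a) bears three adjacent oxygens at C7, C8 and C8a next to the carbon substituent at C4a. This pattern is cut at C5–C6 and C7–C8 into a 3,4-dioxygenated 2-pyrone-5-carboxylate and the ethynyl ether of the complete (2'R,3'R,5'R) epoxy side chain. A single cycloaddition with loss of CO2 should assemble the benzene ring and deliver the C7–O–C1' ether without any substitution next to the epoxide. The pyrone carries a 4-pivalate, which keeps the diene electron-poor and non-acidic and is later removed in the same reduction that prepares the ester carbon for closure of ring B.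

Key step: step 10

Remark: CIP analysis of the target gives 2'R, 3'R, 5'R with C1' and C4' trans on the oxirane, which calls for an E allylic alcohol and D-(−)-diethyl tartrate; 7, 8 and 15 are taken as purchasable.

Abbreviation used in names: R* = [(2R,3R)-3-{(2R)-2-[(tert-butyldimethylsilyl)oxy]-4-methylpent-3-en-1-yl}-3-methyloxiran-2-yl]methyl. C1' is the CH2, C2' and C3' are the oxirane carbons, and C5' carries the silyloxy group.

Step 1
Reactants: 1 dimethyl 3-oxopentanedioate
Product: 2 dimethyl 2-diazo-3-oxopentanedioate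
Conditions: 4-AcNHC6H4SO2N3 (1.0 equiv), Et3N, MeCN, 0 °C to rt
Reagents that add atoms: 4-acetamidobenzenesulfonyl azide, CC(=O)Nc1ccc(cc1)S(=O)(=O)N=[N+]=[N-]
Why: Regitz diazo transfer to a doubly activated methylene; one equivalent of azide should limit transfer to one of the two equivalent CH2 groups.

Step 2
Reactants: 2 dimethyl 2-diazo-3-oxopentanedioate
Product: 3 dimethyl 2-methoxy-3-oxopentanedioate (racemic)
Conditions: Rh2(OAc)4 (1 mol %), MeOH (5 equiv), CH2Cl2, reflux
Reagents that add atoms: methanol, CO
Why: Rhodium-carbenoid O–H insertion of an acceptor-substituted diazo ketone into methanol, which places the future C8 methoxyl; the new centre is lost in step 3.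

Step 3
Reactants: 3 dimethyl 2-methoxy-3-oxopentanedioate
Product: 5 methyl 4-hydroxy-3-methoxy-2-oxo-2H-pyran-5-carboxylate, via methoxymethylidene keto diester 4 (not isolated)
Conditions: HC(OMe)3, Ac2O, 120 °C; evaporate; then 2 M aq. HCl, THF, 50 °C
Reagents that add atoms: trimethyl orthoformate, COC(OC)OC; water, O
Why: Alkoxymethylenation can be completed only at C4, the one CH2 between two carbonyls; acid then hydrolyses the vinylogous ester to the hydroxymethylene tautomer, whose enol oxygen lactonises onto the C1 ester, the usual closure of a 3,5-dioxo ester to a 4-hydroxy-2-pyrone.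

Step 4
Reactants: 5 methyl 4-hydroxy-3-methoxy-2-oxo-2H-pyran-5-carboxylate
Product: 6 methyl 3-methoxy-2-oxo-4-(pivaloyloxy)-2H-pyran-5-carboxylate
Conditions: t-BuCOCl, Et3N, 4-(dimethylamino)pyridine (5 mol %), CH2Cl2, 0 °C
Reagents that add atoms: pivaloyl chloride, CC(C)(C)C(=O)Cl
Why: O-acylation of the vinylogous acid (C3 is blocked, so no C-acylation); the hindered pivalate is chosen over a silyl group because it withdraws electrons from the diene and cannot release the acidic hydroxypyrone, which would add to an ynol ether.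

Step 5
Reactants: 7 3-methylbut-2-enal; 8 allenylboronic acid pinacol ester
Product: 10 (R)-6-methylhept-5-en-1-yn-4-ol, via pinacol borate ester 9 (not isolated)
Conditions: (R)-3,3'-bis(2,4,6-triisopropylphenyl)-1,1'-binaphthyl-2,2'-diyl hydrogen phosphate (10 mol %), PhMe, −20 °C; aq. NaHCO3 work-up
Reagents that add atoms: none
Why: Chiral-phosphoric-acid-catalysed propargylboration: the allenylboronate adds 1,2 through a closed six-membered SE2' transition state to give only the homopropargylic isomer, and the (R)-catalyst, hydrogen-bonded to the boronate oxygen and the formyl hydrogen, should expose the Re face of the enal, which corresponds to R at the carbinol (C5' of the target).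

Step 6
Reactants: 10 (R)-6-methylhept-5-en-1-yn-4-ol
Product: 11 (R)-tert-butyldimethyl[(6-methylhept-5-en-1-yn-4-yl)oxy]silane
Conditions: t-BuMe2SiCl, imidazole, DMF, rt
Reagents that add atoms: tert-butyldimethylsilyl chloride, CC(C)(C)[Si](C)(C)Cl
Why: Standard silylation of a secondary alcohol; the silyl ether should survive alanes, KH, n-BuLi, heat, hydride and MnO2 and is removed last by fluoride.

Step 7
Reactants: 11 (R)-tert-butyldimethyl[(6-methylhept-5-en-1-yn-4-yl)oxy]silane
Product: 13 (2E,5R)-5-[(tert-butyldimethylsilyl)oxy]-3,7-dimethylocta-2,6-dien-1-ol, via alkenyl(dimethyl)alane 12 (not isolated)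
Conditions: Me3Al, Cp2ZrCl2 (25 mol %), CH2Cl2, 0 °C to rt; evaporate; n-BuLi, THF–hexane, −78 to 0 °C; (CH2O)n, rt; aq. KNaC4H4O6 work-up
Reagents that add atoms: trimethylaluminium, C[Al](C)C; formaldehyde (as paraformaldehyde), C=O
Why: Negishi carboalumination adds methyl and aluminium syn across the terminal alkyne with methyl on the internal carbon, and the derived alanate is hydroxymethylated with retention, which fixes the E geometry; the trisubstituted alkene does not react.

Step 8
Reactants: 13 (2E,5R)-5-[(tert-butyldimethylsilyl)oxy]-3,7-dimethylocta-2,6-dien-1-ol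
Product: 14 [(2R,3R)-3-{(2R)-2-[(tert-butyldimethylsilyl)oxy]-4-methylpent-3-en-1-yl}-3-methyloxiran-2-yl]methanol (R*–OH)
Conditions: Ti(OiPr)4 (10 mol %), D-(−)-diethyl tartrate (12 mol %), t-BuOOH, 4 Å molecular sieves (Na12Al12Si12O48), CH2Cl2, −20 °C
Reagents that add atoms: tert-butyl hydroperoxide, CC(C)(C)OO
Why: Sharpless asymmetric epoxidation: only the free primary allylic alcohol binds titanium, so the C6'=C7' alkene is untouched, and for an E 3,3-disubstituted allylic alcohol the D-(−)-tartrate should deliver oxygen to the face that gives C2' R and C3' R, reagent control overriding the remote C5' centre.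

Step 9
Reactants: 14 R*–OH; 15 trichloroethene
Product: 17 (2R,3R)-2-{(2R)-2-[(tert-butyldimethylsilyl)oxy]-4-methylpent-3-en-1-yl}-3-[(ethynyloxy)methyl]-2-methyloxirane (R*–O–C≡CH), via (E)-1,2-dichlorovinyl ether 16 (not isolated)
Conditions: KH, THF, 0 °C; Cl2C=CHCl, −50 °C to rt; then n-BuLi (2.4 equiv), −78 to −40 °C; MeOH, −78 °C; Et3N-deactivated SiO2
Reagents that add atoms: none
Why: The alkoxide adds anti to dichloroacetylene formed in situ, and n-BuLi then effects dehydrochlorination and chlorine–lithium exchange to the lithium alkynyl ether, which methanol protonates (the standard alcohol-to-ethynyl-ether sequence); the epoxide has to be in place first, because the ethynyl ether of allylic alcohol 13 would undergo (3,3) rearrangement to a ketene.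

Step 10
Reactants: 6 methyl 3-methoxy-2-oxo-4-(pivaloyloxy)-2H-pyran-5-carboxylate; 17 R*–O–C≡CH
Product: 19 methyl 3-methoxy-2-(pivaloyloxy)-4-(R*O)benzoate, via bicyclic lactone 18 (not isolated)
Conditions: PhMe, 100 °C, sealed tube (6 in slight excess)
Reagents that add atoms: none
Why: Proposed new method: the electron-rich alkynyl ether (HOMO) and the acceptor-substituted pyrone (LUMO) should combine in an asynchronous inverse-electron-demand (4+2) cycloaddition, the alkyne CH bonding in advance to pyrone C6 and the oxygen-bearing carbon to C3, to give the 2-oxabicyclo[2.2.2]octadienone 18, which expels CO2 by retro-(4+2) reaction and becomes aromatic. The closest known reaction type is the cycloaddition–decarboxylation of methyl 2-oxo-2H-pyran-5-carboxylate with alkoxyalkynes, enol ethers and ketene acetals; it has not been shown for a pyrone carrying oxygen at both C3 and C4. Ring A is closed by intermolecular cycloaddition across the diene termini (coumarin bonds C5–C6 and C7–C8) and is released as a benzene ring by cycloreversion of the lactone bridge. No stereocentre is created in 19: the two bridgehead centres of 18 form without control and vanish with CO2, and C2', C3' and C5' are insulated spectators. The step needs regioselectivity, which the polarisation of the partners secures (C6 is the beta carbon of the acrylate and the remote terminus of the vinylogous lactone, the CH end of the ynol ether is its nucleophilic carbon), so the ether lands para to the ester. It also needs chemoselectivity for the alkyne over the trisubstituted alkene and the epoxide, secured by the much higher HOMO of the ynol ether and by neutral thermal conditions, while the pivalate keeps the diene electron-poor and free of an acidic OH.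

Step 11
Reactants: 19 methyl 3-methoxy-2-(pivaloyloxy)-4-(R*O)benzoate
Product: 20 6-(hydroxymethyl)-2-methoxy-3-(R*O)phenol
Conditions: (iBu)2AlH (5 equiv), CH2Cl2, −78 to −40 °C; aq. KNaC4H4O6 work-up; crude product taken on
Reagents that add atoms: none
Why: Hydride reduction of both esters at low temperature: the aryl pivalate is cleaved to the aluminium phenoxide and the methyl ester is reduced to the benzylic alcohol, while epoxide, silyl ether and alkene should be inert to (iBu)2AlH at this temperature.

Step 12
Reactants: 20 6-(hydroxymethyl)-2-methoxy-3-(R*O)phenol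
Product: 21 2-hydroxy-3-methoxy-4-(R*O)benzaldehyde
Conditions: MnO2 (activated, 15 equiv), CH2Cl2, rt
Reagents that add atoms: none
Why: Selective MnO2 oxidation of a benzylic alcohol, a standard way from salicyl alcohols to salicylaldehydes; the only other oxidisable alcohol (allylic C5'–OH) is silylated.

Step 13
Reactants: 21 2-hydroxy-3-methoxy-4-(R*O)benzaldehyde
Product: 23 8-methoxy-7-(R*O)-2H-chromen-2-one, via aryl phosphoranylideneacetate 22 (not isolated)
Conditions: Ph3P=C=C=O (1.2 equiv), PhMe, 90 °C
Reagents that add atoms: ketenylidenetriphenylphosphorane, O=C=C=P(c1ccccc1)(c1ccccc1)c1ccccc1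
Why: The phenol adds across the ketene C=C to give an ester-stabilised ylide, which closes ring B by intramolecular Wittig reaction with the ortho aldehyde (the ring enforces the cis alkene), the known neutral conversion of salicylaldehydes into coumarins.

Step 14
Reactants: 23 8-methoxy-7-(R*O)-2H-chromen-2-one
Product: 24 7-{[(2R,3R)-3-[(2R)-2-hydroxy-4-methylpent-3-en-1-yl]-3-methyloxiran-2-yl]methoxy}-8-methoxy-2H-chromen-2-one
Conditions: Bu4NF, AcOH (1 equiv each), THF, 0 °C to rt
Reagents that add atoms: none
Why: Fluoride cleavage of the secondary silyl ether; acetic acid buffering should keep the lactone closed and prevent the freed C5' hydroxyl from attacking the epoxide, for which only 4-exo or 5-endo modes are available.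

Compound list
1 | dimethyl 3-oxopentanedioate | COC(=O)CC(=O)CC(=O)OC | starting material
2 | dimethyl 2-diazo-3-oxopentanedioate | COC(=O)CC(=O)C(=[N+]=[N-])C(=O)OC | intermediate
3 | dimethyl 2-methoxy-3-oxopentanedioate (racemic) | COC(=O)CC(=O)C(OC)C(=O)OC | intermediate
4 | dimethyl 2-methoxy-4-(methoxymethylidene)-3-oxopentanedioate (E/Z mixture, formed in situ) | COC=C(C(=O)OC)C(=O)C(OC)C(=O)OC | intermediate
5 | methyl 4-hydroxy-3-methoxy-2-oxo-2H-pyran-5-carboxylate | COC(=O)C1=COC(=O)C(OC)=C1O | intermediate
6 | methyl 3-methoxy-2-oxo-4-(pivaloyloxy)-2H-pyran-5-carboxylate | COC(=O)C1=COC(=O)C(OC)=C1OC(=O)C(C)(C)C | intermediate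
7 | 3-methylbut-2-enal | CC(C)=CC=O | starting material
8 | allenylboronic acid pinacol ester, 4,4,5,5-tetramethyl-2-(propa-1,2-dien-1-yl)-1,3,2-dioxaborolane | C=C=CB1OC(C)(C)C(C)(C)O1 | starting material
9 | 4,4,5,5-tetramethyl-2-{[(4R)-6-methylhept-5-en-1-yn-4-yl]oxy}-1,3,2-dioxaborolane (formed in situ) | C#CC[C@@H](OB1OC(C)(C)C(C)(C)O1)C=C(C)C | intermediate
10 | (R)-6-methylhept-5-en-1-yn-4-ol | C#CC[C@@H](O)C=C(C)C | intermediate
11 | (R)-tert-butyldimethyl[(6-methylhept-5-en-1-yn-4-yl)oxy]silane | C#CC[C@@H](O[Si](C)(C)C(C)(C)C)C=C(C)C | intermediate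
12 | dimethyl{(1E,4R)-4-[(tert-butyldimethylsilyl)oxy]-2,6-dimethylhepta-1,5-dien-1-yl}alumane (formed in situ) | C[Al](C)/C=C(\C)C[C@@H](O[Si](C)(C)C(C)(C)C)C=C(C)C | intermediate
13 | (2E,5R)-5-[(tert-butyldimethylsilyl)oxy]-3,7-dimethylocta-2,6-dien-1-ol | OC/C=C(\C)C[C@@H](O[Si](C)(C)C(C)(C)C)C=C(C)C | intermediate
14 | [(2R,3R)-3-{(2R)-2-[(tert-butyldimethylsilyl)oxy]-4-methylpent-3-en-1-yl}-3-methyloxiran-2-yl]methanol (R*–OH) | OC[C@H]1O[C@]1(C)C[C@@H](O[Si](C)(C)C(C)(C)C)C=C(C)C | intermediate
15 | trichloroethene | ClC=C(Cl)Cl | starting material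
16 | (E)-1,2-dichlorovinyl ether R*–O–C(Cl)=CHCl (formed in situ) | Cl/C=C(/Cl)OC[C@H]1O[C@]1(C)C[C@@H](O[Si](C)(C)C(C)(C)C)C=C(C)C | intermediate
17 | (2R,3R)-2-{(2R)-2-[(tert-butyldimethylsilyl)oxy]-4-methylpent-3-en-1-yl}-3-[(ethynyloxy)methyl]-2-methyloxirane (R*–O–C≡CH) | C#COC[C@H]1O[C@]1(C)C[C@@H](O[Si](C)(C)C(C)(C)C)C=C(C)C | intermediate
18 | methyl 4-methoxy-3-oxo-8-(pivaloyloxy)-5-(R*O)-2-oxabicyclo[2.2.2]octa-5,7-diene-7-carboxylate (both bridgehead epimers, formed in situ) | O=C1OC2C=C(OC[C@H]3O[C@]3(C)C[C@@H](O[Si](C)(C)C(C)(C)C)C=C(C)C)C1(OC)C(OC(=O)C(C)(C)C)=C2C(=O)OC | intermediate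
19 | methyl 3-methoxy-2-(pivaloyloxy)-4-(R*O)benzoate | COC(=O)c1ccc(OC[C@H]2O[C@]2(C)C[C@@H](O[Si](C)(C)C(C)(C)C)C=C(C)C)c(OC)c1OC(=O)C(C)(C)C | intermediate
20 | 6-(hydroxymethyl)-2-methoxy-3-(R*O)phenol | OCc1ccc(OC[C@H]2O[C@]2(C)C[C@@H](O[Si](C)(C)C(C)(C)C)C=C(C)C)c(OC)c1O | intermediate
21 | 2-hydroxy-3-methoxy-4-(R*O)benzaldehyde | O=Cc1ccc(OC[C@H]2O[C@]2(C)C[C@@H](O[Si](C)(C)C(C)(C)C)C=C(C)C)c(OC)c1O | intermediate
22 | 6-formyl-2-methoxy-3-(R*O)phenyl 2-(triphenylphosphoranylidene)acetate (formed in situ) | O=Cc1ccc(OC[C@H]2O[C@]2(C)C[C@@H](O[Si](C)(C)C(C)(C)C)C=C(C)C)c(OC)c1OC(=O)C=P(c1ccccc1)(c1ccccc1)c1ccccc1 | intermediate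
23 | 8-methoxy-7-(R*O)-2H-chromen-2-one | COc1c(OC[C@H]2O[C@]2(C)C[C@@H](O[Si](C)(C)C(C)(C)C)C=C(C)C)ccc2ccc(=O)oc12 | intermediate
24 | 7-{[(2R,3R)-3-[(2R)-2-hydroxy-4-methylpent-3-en-1-yl]-3-methyloxiran-2-yl]methoxy}-8-methoxy-2H-chromen-2-one | COc1c(OC[C@H]2O[C@]2(C)C[C@@H](O)C=C(C)C)ccc2ccc(=O)oc12 | target

Total step count: 14 (pyrone branch steps 1–4, side-chain branch steps 5–9, union and endgame steps 10–14).
Longest linear sequence: 10 steps (steps 5 to 14, from 7 and 8 to 24).

Steps most likely to fail

1. Step 10. The donor oxygens at C3 and C4 of the pyrone may raise its LUMO so far that cycloaddition becomes slower than thermal oligomerisation or adventitious hydration of the ynol ether. The addition may also turn stepwise and end in a (2+2) adduct at the pyrone C5=C6 bond. The fallback makes the aryl ether by known substitution chemistry instead of cycloaddition. It sets out from epoxy alcohol 14, which is coupled with purchasable 7-hydroxy-8-methoxy-2H-chromen-2-one F1 in a Mitsunobu reaction (PPh3, diisopropyl azodicarboxylate, THF, 0 °C to rt; SN2 at the primary C1', epoxide untouched). This should give 23 directly, where the route is rejoined before step 14.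

2. Step 9. The potassium alkoxide of the 2,3-epoxy alcohol may undergo Payne rearrangement, or the oxirane may be opened or isomerised by KH or n-BuLi before the vinyl ether has formed. The terminal ynol ether may also hydrate during isolation. The fallback avoids the alkoxide and brings in the alkyne carbons by olefination of an ester. It sets out from 14, which is formylated (HCO2Ac, pyridine, 0 °C) to the formate F2. Wittig-type dichloromethylenation (PPh3, CCl4, THF, 60 °C) should give the 2,2-dichlorovinyl ether F3. Treatment with n-BuLi (2.2 equiv, THF, −78 °C; dehydrochlorination and chlorine–lithium exchange) and a methanol quench return the route to 17.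

3. Step 11. Once the pivalate is cleaved, the aluminium phenoxide next to the ester may retard its reduction, and warming to force it may let the hydride open the epoxide. The electron-rich salicyl alcohol may also ionise to an ortho-quinone methide on work-up. The fallback masks the phenol before reduction and sets out from 19. Methanolysis (NaOMe, MeOH, 0 °C) should give the methyl salicylate F4, which is silylated (t-BuMe2SiCl, imidazole, 4-(dimethylamino)pyridine, DMF) to the aryl silyl ether F5. The unchelated ester is then reduced at −78 °C ((iBu)2AlH, CH2Cl2) to the benzylic alcohol F6 and oxidised (MnO2, CH2Cl2) to the aldehyde F7. Selective cleavage of the aryl silyl ether (KHF2, MeOH, rt) returns the route to 21.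

Further compounds
F1 | step 10 | 7-hydroxy-8-methoxy-2H-chromen-2-one | COc1c(O)ccc2ccc(=O)oc12
F2 | step 9 | R* formate, [(2R,3R)-3-{(2R)-2-[(tert-butyldimethylsilyl)oxy]-4-methylpent-3-en-1-yl}-3-methyloxiran-2-yl]methyl formate | O=COC[C@H]1O[C@]1(C)C[C@@H](O[Si](C)(C)C(C)(C)C)C=C(C)C
F3 | step 9 | 2,2-dichlorovinyl ether R*–O–CH=CCl2 | ClC(Cl)=COC[C@H]1O[C@]1(C)C[C@@H](O[Si](C)(C)C(C)(C)C)C=C(C)C
F4 | step 11 | methyl 2-hydroxy-3-methoxy-4-(R*O)benzoate | COC(=O)c1ccc(OC[C@H]2O[C@]2(C)C[C@@H](O[Si](C)(C)C(C)(C)C)C=C(C)C)c(OC)c1O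
F5 | step 11 | methyl 2-[(tert-butyldimethylsilyl)oxy]-3-methoxy-4-(R*O)benzoate | COC(=O)c1ccc(OC[C@H]2O[C@]2(C)C[C@@H](O[Si](C)(C)C(C)(C)C)C=C(C)C)c(OC)c1O[Si](C)(C)C(C)(C)C
F6 | step 11 | {2-[(tert-butyldimethylsilyl)oxy]-3-methoxy-4-(R*O)phenyl}methanol | OCc1ccc(OC[C@H]2O[C@]2(C)C[C@@H](O[Si](C)(C)C(C)(C)C)C=C(C)C)c(OC)c1O[Si](C)(C)C(C)(C)C
F7 | step 11 | 2-[(tert-butyldimethylsilyl)oxy]-3-methoxy-4-(R*O)benzaldehyde | O=Cc1ccc(OC[C@H]2O[C@]2(C)C[C@@H](O[Si](C)(C)C(C)(C)C)C=C(C)C)c(OC)c1O[Si](C)(C)C(C)(C)C
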